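## Analysis of the target

The target (C32H22O10) is a biflavone ether. An acacetin unit (unit 1: 5,7-dihydroxy-4'-methoxyflavone, rings A, C and B, atoms O1–C8a and C1'–C6') is bound at C8 through an ether oxygen to C4''' of a genkwanin unit (unit 2: 5''-hydroxy-7''-methoxyflavone, atoms O1''–C8a'' and C1'''–C6'''). All rings are planar and there is no stereocenter, so the problem is one of regiochemistry and of telling oxygen atoms apart. The sensitive groups are the three phenols (5-OH and 5''-OH chelated, 7-OH acidic), the two γ-pyranones, which hot hydroxide opens, and the two aryl methyl ethers, which must survive the final unmasking of the phenols. The difficulty lies in ring A of unit 1, a 1,2,3,5-tetraoxygenated benzene in which each oxygen has a different fate, and in the crowded diaryl ether at C8, which has oxygen-bearing carbons on both sides. Putting the aryloxy group onto a finished 5,7-dioxygenated flavone would have to distinguish C8 from C6, and annulating a pyranone onto a symmetrically protected ring would have to distinguish two ortho carbons. The strategy rests on one feature of ring A: O1 sits on C8a, whose neighbours are C8 (carrying the aryloxy group) and C4a, so C4a is the only unsubstituted carbon ortho to O1. An acyl carbon tethered to O1 through the C2=C3 enol ether can therefore reach C4a and nothing else, and forming C4–C4a last closes ring C without a regiochemical decision. Unit 2 poses no such problem, because its ring A comes from a ketone with two equivalent hydroxyl groups.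

## Retrosynthetic reasoning

**20 to 19.** The two O–benzyl bonds at O5 and O7 are cut last. Free hydroxyls on ring A of unit 1 would interfere with every acylation and base-mediated step before, and benzyl ethers come off by hydrogenolysis, which leaves the two methyl ethers alone. The 5''-OH is chelated and needs no protection.

**19 to 18.** The O1''–C2'' bond of unit 2 is cut, which opens its pyranone to the 1,3-diketone 18. The forward reaction is a cyclodehydration. Both hydroxyls of 18 flanking the ketone are equivalent, so either closure gives the same 5''-hydroxy-7''-methoxy pattern.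

**18 to 17 to 15 + 16.** The C2''–C3'' bond is cut, which leads back to the aryl ester 17 (an intramolecular O-to-C acyl shift in the forward sense), and then the ester C–O bond, which gives acid 15 and the symmetric ketone 16. This divides the molecule at the only place where a small commercial piece falls off and where the C–C bond can form through a six-membered transition state. Acid 15 comes from its methyl ester 14.

**14 to 12 (key disconnection).** The C4–C4a bond of unit 1 is cut, leaving the (Z)-3-aryloxycinnamic acid 12. Cutting here and not at O1–C2 or C2–C3 means the ring carbon is chosen by the tether: the acyl group hangs on O1, and the only free ortho carbon is C4a. The forward reaction must acylate a very electron-rich ring under conditions mild enough for benzyl ethers and a methyl ester.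

**12 to 11 to 8 + 10.** The O1–C2 bond is cut: phenol 8 adds to the ynoate 10, and the tert-butyl ester of the adduct 11 is then removed by acid while the methyl benzoate stays. Ester 10 comes from the commercial acid 9.

**8 to 7 to 5 + 6.** The O–C4''' bond of the diaryl ether is cut. The phenoxide of 5 displaces the fluorine of 6, whose para ester both activates the ring and is the later handle for unit 2. The methoxymethyl group of 7 keeps the future O1 masked during this step and is then removed to give 8.

**5 to 3 to 2 to 1.** The oxygen on the future C8 is traced back to the formyl carbon of 1 through an aryl formate. The formyl group is what differentiates the three hydroxyls of 1: the hydrogen-bonded one stays free during benzylation (2) and receives the temporary acetal (3), and the formyl group is then exchanged for oxygen (5).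

## Alternatives that were turned down

**Alternative 1:** The para-phenylene ring of unit 2 is taken apart at C3'''–C4''' and C5'''–C6'''. In the forward sense the aryl ethynyl ether A2 (from phenol 5) and methyl coumalate A3 undergo an inverse-demand [4+2] cycloaddition followed by decarboxylative cycloreversion, giving the 4-aryloxybenzoate A1, which has the same constitution as 7.
- For it: the para relationship follows from the polarisation of both partners, no metal is needed, and bond formation takes place away from the crowded oxygen.
- Against it: A2 needs two further steps from 5 by way of a dichlorovinyl ether and strong base, and an ynol ether on a ring with three more oxygen substituents is prone to hydration and polymerisation. The sequence also ends at a compound that the chosen route reaches from 5 and 6 in one step.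
- Comparison: on the hindered C–O bond this alternative is the stronger one. In its place the chosen strategy offers a one-step ether synthesis from shelf reagents with a copper-catalysed coupling in reserve, and it spends its key step on the ring fusion of unit 1, which Alternative 1 leaves unsolved.

**Alternative 2:** Three bonds of ring C of unit 2 are cut (O1''–C8a'', C4''–C4a'' and O1''–C2''). In the forward sense fluoride releases 3,5-dimethoxybenzyne from the silyl triflate A5. The carboxylate of the arylpropiolic acid A6, which carries the protected unit 1, adds at the aryne carbon distal to the methoxy group, the aryl anion takes the acyl carbon, and the phenoxide closes onto the ynone to give A4.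
- For it: one operation forms three bonds and a ring, and it would replace esterification, acyl shift and cyclodehydration. It is more convergent than the chosen end-game.
- Against it: protonation of the aryl anion before the acyl shift (a four-membered transition state) gives a plain aryl ester. The aryne can also be trapped by the many nucleophilic sites of A6. A5 and A6 each need several steps. A4 carries a 5''-methyl ether that must later be removed by chelation-directed demethylation without touching the 7''- and 4'-methyl ethers.
- Comparison: this alternative is stronger on bond count per step. The chosen strategy offers instead a key step that is intramolecular, has only one position within reach and is run early on inexpensive material, while unit 2 is finished by predictable classical steps.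

**Alternative 3:** The C2=C3 bond of unit 1 is cut. In the forward sense the aryl vinyl ketone A8, bearing an ortho 1-(4-methoxyphenyl)vinyl ether, undergoes ring-closing metathesis with a ruthenium alkylidene catalyst of the second generation to give the flavone A7.
- For it: conditions are neutral, the closure itself has no regiochemical choice, and the masked aldehyde of A7 would allow a chalcone route to unit 2.
- Against it: the C4–C4a bond must already be in place, so the ortho acylation of the tetraoxygenated ring has to be solved separately. The enol ether requires methylenation of an aryl ester with a titanium carbenoid, and the vinyl ketone is polymerisable. Metathesis must join an electron-poor enone to a 1,1-disubstituted electron-rich enol ether, a poorly matched pair.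
- Comparison: both closures are equally certain in position. The chosen strategy forms C4–C4a and closes the ring in the same event, needs fewer steps and avoids fragile intermediates.

Key step: step 9

Assumption: compounds 11, 12 and 13 are drawn and named as the Z isomers. Any E isomer formed in step 7 is carried along, because the acidic medium of steps 8 and 9 interconverts the two geometries.

## Route

Step 1
Reactants: 1 2,4,6-trihydroxybenzaldehyde
Product: 2 2,4-bis(benzyloxy)-6-hydroxybenzaldehyde
Conditions: BnBr (2.1 equiv), K2CO3 (2.2 equiv), DMF, 0 °C to rt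
Reagents that add atoms: benzyl bromide, BrCc1ccccc1
Why: Williamson etherification; the 4-OH is the most acidic and one ortho OH follows, while the last ortho OH stays hydrogen-bonded to the formyl oxygen and is much less nucleophilic, so alkylation should stop at the 2,4-dibenzyl ether.

Step 2
Reactants: 2 2,4-bis(benzyloxy)-6-hydroxybenzaldehyde
Product: 3 2,4-bis(benzyloxy)-6-(methoxymethoxy)benzaldehyde
Conditions: NaH, DMF, 0 °C; then MOMCl, 0 °C to rt
Reagents that add atoms: chloromethyl methyl ether, COCCl
Why: NaH breaks the chelate and the phenoxide is alkylated by the chloromethyl ether (Williamson-type acetal formation). The acetal marks the oxygen that becomes O1 and is later removable by acid without touching benzyl ethers.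

Step 3
Reactants: 3 2,4-bis(benzyloxy)-6-(methoxymethoxy)benzaldehyde
Product: 5 2,4-bis(benzyloxy)-6-(methoxymethoxy)phenol, via aryl formate 4 (not isolated)
Conditions: mCPBA, CH2Cl2, 0 °C to rt; aqueous NaHCO3/Na2S2O3 wash; then K2CO3 (cat.), MeOH, rt, under N2
Reagents that add atoms: 3-chloroperoxybenzoic acid, OOC(=O)c1cccc(Cl)c1
Why: Baeyer–Villiger (Dakin-type) oxidation; the trialkoxyaryl group migrates readily to oxygen in the Criegee intermediate and the formate is removed by methanolysis. The former formyl position thus becomes the phenol oxygen that will carry the aryl ether.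

Step 4
Reactants: 5 2,4-bis(benzyloxy)-6-(methoxymethoxy)phenol; 6 methyl 4-fluorobenzoate
Product: 7 methyl 4-[2,4-bis(benzyloxy)-6-(methoxymethoxy)phenoxy]benzoate
Conditions: Cs2CO3, DMSO, 100 °C, under N2
Reagents that add atoms: none
Why: Nucleophilic aromatic substitution by addition–elimination; the para ester stabilises the Meisenheimer intermediate and fluorine is the best leaving group for this mechanism. The loosely paired cesium phenoxide in DMSO should compensate for the two ortho substituents.

Step 5
Reactants: 7 methyl 4-[2,4-bis(benzyloxy)-6-(methoxymethoxy)phenoxy]benzoate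
Product: 8 methyl 4-[2,4-bis(benzyloxy)-6-hydroxyphenoxy]benzoate
Conditions: HCl (cat.), MeOH/THF, 45 °C
Reagents that add atoms: none
Why: Acid-catalysed acetal exchange removes the methoxymethyl group. Benzyl ethers, the diaryl ether and the methyl ester (in methanol) are inert under these conditions.

Step 6
Reactants: 9 3-(4-methoxyphenyl)propiolic acid
Product: 10 tert-butyl 3-(4-methoxyphenyl)propiolate
Conditions: t-BuOC(=NH)CCl3, BF3·OEt2 (cat.), CH2Cl2/cyclohexane, rt
Reagents that add atoms: tert-butyl 2,2,2-trichloroacetimidate, CC(C)(C)OC(=N)C(Cl)(Cl)Cl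
Why: Acid-catalysed tert-butyl transfer from the imidate to the carboxylic acid under nearly neutral conditions, which avoids decarboxylation of the ynoic acid. The tert-butyl ester is chosen because acid removes it in the presence of the methyl benzoate.

Step 7
Reactants: 8 methyl 4-[2,4-bis(benzyloxy)-6-hydroxyphenoxy]benzoate; 10 tert-butyl 3-(4-methoxyphenyl)propiolate
Product: 11 tert-butyl (Z)-3-{3,5-bis(benzyloxy)-2-[4-(methoxycarbonyl)phenoxy]phenoxy}-3-(4-methoxyphenyl)acrylate
Conditions: K2CO3 (0.3 equiv), DMF, 80 °C
Reagents that add atoms: none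
Why: Base-catalysed oxa-Michael addition of the phenoxide to the β-carbon of the ynoate, then protonation of the allenolate; anti addition places the aryloxy group cis to the ester (Z). This forms O1–C2 of unit 1.

Step 8
Reactants: 11 tert-butyl (Z)-3-{3,5-bis(benzyloxy)-2-[4-(methoxycarbonyl)phenoxy]phenoxy}-3-(4-methoxyphenyl)acrylate
Product: 12 (Z)-3-{3,5-bis(benzyloxy)-2-[4-(methoxycarbonyl)phenoxy]phenoxy}-3-(4-methoxyphenyl)acrylic acid
Conditions: CF3CO2H/CH2Cl2 (1:4), anhydrous, 0 °C to rt; evaporation from toluene
Reagents that add atoms: none
Why: Acidolysis of the tert-butyl ester by alkyl–oxygen cleavage; the methyl ester and benzyl ethers are stable to anhydrous trifluoroacetic acid at room temperature. Exclusion of water prevents hydrolysis of the vinylogous carbonate.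

Step 9
Reactants: 12 (Z)-3-{3,5-bis(benzyloxy)-2-[4-(methoxycarbonyl)phenoxy]phenoxy}-3-(4-methoxyphenyl)acrylic acid
Product: 14 methyl 4-{[5,7-bis(benzyloxy)-2-(4-methoxyphenyl)-4-oxo-4H-chromen-8-yl]oxy}benzoate, via trifluoroacetic mixed anhydride 13 (not isolated)
Conditions: (CF3CO)2O (1.5 equiv), CH2Cl2, 0 °C to rt; aqueous NaHCO3 quench
Reagents that add atoms: none
Why: The anhydride converts acid 12 into the mixed anhydride 13, whose acyl carbon (as such or as an incipient acylium ion) is attacked by the ring carbon ortho to the enol ether oxygen, and loss of a proton from the arenium ion gives the pyranone. The closest known reaction type is the acid-mediated cycloacylation of 3-aryloxycinnamic acids to flavones, an intramolecular Friedel–Crafts acylation. Ring C closes as a six-membered ring in a 6-exo-trig sense at the anhydride carbonyl, running from O1 through C2, C3 and C4 onto C4a. No stereocenter is formed. The step needs regioselectivity for C4a, and the substrate secures it: the tether starts at the one oxygen whose other ortho carbon already carries the aryloxy group, so C4a is the only carbon within reach, and it is also ortho and para to the two benzyloxy groups. Only the Z acid can close, but the trifluoroacetic acid set free protonates the enol ether at the α-carbon (the future C3) and lets any E isomer rotate into the Z form. The mild activator should leave the benzyl ethers, the methyl ester and the diaryl ether intact, and near-stoichiometric anhydride at 0 °C limits intermolecular trifluoroacetylation of the electron-rich ring.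

Step 10
Reactants: 14 methyl 4-{[5,7-bis(benzyloxy)-2-(4-methoxyphenyl)-4-oxo-4H-chromen-8-yl]oxy}benzoate
Product: 15 4-{[5,7-bis(benzyloxy)-2-(4-methoxyphenyl)-4-oxo-4H-chromen-8-yl]oxy}benzoic acid
Conditions: LiOH·H2O, THF/MeOH/H2O, rt; then 1 M HCl
Reagents that add atoms: lithium hydroxide, [Li+].[OH-]
Why: Saponification of the only ester in the molecule. The electron-rich, fully substituted pyranone is a poor acceptor for hydroxide at room temperature.

Step 11
Reactants: 15 4-{[5,7-bis(benzyloxy)-2-(4-methoxyphenyl)-4-oxo-4H-chromen-8-yl]oxy}benzoic acid; 16 2,6-dihydroxy-4-methoxyacetophenone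
Product: 17 2-acetyl-3-hydroxy-5-methoxyphenyl 4-{[5,7-bis(benzyloxy)-2-(4-methoxyphenyl)-4-oxo-4H-chromen-8-yl]oxy}benzoate
Conditions: DIC, DMAP (cat.), 16 (2.5 equiv), CH2Cl2/THF, 0 °C to rt
Reagents that add atoms: none
Why: Steglich esterification through the acylpyridinium ion. The two hydroxyls of 16 are equivalent by symmetry, and an excess of 16 keeps the acylation at the monoester.

Step 12
Reactants: 17 2-acetyl-3-hydroxy-5-methoxyphenyl 4-{[5,7-bis(benzyloxy)-2-(4-methoxyphenyl)-4-oxo-4H-chromen-8-yl]oxy}benzoate
Product: 18 1-(4-{[5,7-bis(benzyloxy)-2-(4-methoxyphenyl)-4-oxo-4H-chromen-8-yl]oxy}phenyl)-3-(2,6-dihydroxy-4-methoxyphenyl)propane-1,3-dione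
Conditions: LiN(SiMe3)2 (3.3 equiv), THF, −78 °C to rt; then 1 M HCl
Reagents that add atoms: none
Why: Baker–Venkataraman rearrangement; the lithium enolate of the acetyl group attacks the neighbouring ester carbonyl through a six-membered transition state, moving the acyl group from oxygen to carbon. Three equivalents of the non-nucleophilic base cover the phenol, the enolate and the acidic diketone.

Step 13
Reactants: 18 1-(4-{[5,7-bis(benzyloxy)-2-(4-methoxyphenyl)-4-oxo-4H-chromen-8-yl]oxy}phenyl)-3-(2,6-dihydroxy-4-methoxyphenyl)propane-1,3-dione
Product: 19 5,7-bis(benzyloxy)-8-[4-(5-hydroxy-7-methoxy-4-oxo-4H-chromen-2-yl)phenoxy]-2-(4-methoxyphenyl)-4H-chromen-4-one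
Conditions: NaOAc, AcOH, 100 °C
Reagents that add atoms: none
Why: Cyclodehydration of the 2-hydroxyaryl 1,3-diketone (hemiketal formation, then loss of water) closes ring C of unit 2. Either hydroxyl gives the same product, the other becomes the chelated 5''-OH, and buffered acetic acid spares the benzyl ethers.

Step 14
Reactants: 19 5,7-bis(benzyloxy)-8-[4-(5-hydroxy-7-methoxy-4-oxo-4H-chromen-2-yl)phenoxy]-2-(4-methoxyphenyl)-4H-chromen-4-one
Product: 20 5,7-dihydroxy-8-[4-(5-hydroxy-7-methoxy-4-oxo-4H-chromen-2-yl)phenoxy]-2-(4-methoxyphenyl)-4H-chromen-4-one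
Conditions: H2 (1 atm), 10% Pd/C, THF/MeOH, rt
Reagents that add atoms: none
Why: Hydrogenolysis of the two benzylic C–O bonds. The methyl ethers, the diaryl ether and, at one atmosphere and room temperature, the pyranone double bonds should not be touched.

## Compound list

1 | 2,4,6-trihydroxybenzaldehyde | O=Cc1c(O)cc(O)cc1O | starting material
2 | 2,4-bis(benzyloxy)-6-hydroxybenzaldehyde | O=Cc1c(O)cc(OCc2ccccc2)cc1OCc1ccccc1 | intermediate
3 | 2,4-bis(benzyloxy)-6-(methoxymethoxy)benzaldehyde | COCOc1cc(OCc2ccccc2)cc(OCc2ccccc2)c1C=O | intermediate
4 | 2,4-bis(benzyloxy)-6-(methoxymethoxy)phenyl formate | COCOc1cc(OCc2ccccc2)cc(OCc2ccccc2)c1OC=O | intermediate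
5 | 2,4-bis(benzyloxy)-6-(methoxymethoxy)phenol | COCOc1cc(OCc2ccccc2)cc(OCc2ccccc2)c1O | intermediate
6 | methyl 4-fluorobenzoate | COC(=O)c1ccc(F)cc1 | starting material
7 | methyl 4-[2,4-bis(benzyloxy)-6-(methoxymethoxy)phenoxy]benzoate | COC(=O)c1ccc(Oc2c(OCOC)cc(OCc3ccccc3)cc2OCc2ccccc2)cc1 | intermediate
8 | methyl 4-[2,4-bis(benzyloxy)-6-hydroxyphenoxy]benzoate | COC(=O)c1ccc(Oc2c(O)cc(OCc3ccccc3)cc2OCc2ccccc2)cc1 | intermediate
9 | 3-(4-methoxyphenyl)propiolic acid | COc1ccc(C#CC(=O)O)cc1 | starting material
10 | tert-butyl 3-(4-methoxyphenyl)propiolate | COc1ccc(C#CC(=O)OC(C)(C)C)cc1 | intermediate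
11 | tert-butyl (Z)-3-{3,5-bis(benzyloxy)-2-[4-(methoxycarbonyl)phenoxy]phenoxy}-3-(4-methoxyphenyl)acrylate | CC(C)(C)OC(=O)/C=C(\Oc1cc(OCc2ccccc2)cc(OCc2ccccc2)c1Oc1ccc(C(=O)OC)cc1)c1ccc(OC)cc1 | intermediate
12 | (Z)-3-{3,5-bis(benzyloxy)-2-[4-(methoxycarbonyl)phenoxy]phenoxy}-3-(4-methoxyphenyl)acrylic acid | OC(=O)/C=C(\Oc1cc(OCc2ccccc2)cc(OCc2ccccc2)c1Oc1ccc(C(=O)OC)cc1)c1ccc(OC)cc1 | intermediate
13 | (Z)-3-{3,5-bis(benzyloxy)-2-[4-(methoxycarbonyl)phenoxy]phenoxy}-3-(4-methoxyphenyl)acrylic trifluoroacetic anhydride | O=C(OC(=O)/C=C(\Oc1cc(OCc2ccccc2)cc(OCc2ccccc2)c1Oc1ccc(C(=O)OC)cc1)c1ccc(OC)cc1)C(F)(F)F | intermediate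
14 | methyl 4-{[5,7-bis(benzyloxy)-2-(4-methoxyphenyl)-4-oxo-4H-chromen-8-yl]oxy}benzoate | COc1ccc(-c2cc(=O)c3c(OCc4ccccc4)cc(OCc4ccccc4)c(Oc4ccc(C(=O)OC)cc4)c3o2)cc1 | intermediate
15 | 4-{[5,7-bis(benzyloxy)-2-(4-methoxyphenyl)-4-oxo-4H-chromen-8-yl]oxy}benzoic acid | COc1ccc(-c2cc(=O)c3c(OCc4ccccc4)cc(OCc4ccccc4)c(Oc4ccc(C(=O)O)cc4)c3o2)cc1 | intermediate
16 | 2,6-dihydroxy-4-methoxyacetophenone | CC(=O)c1c(O)cc(OC)cc1O | starting material
17 | 2-acetyl-3-hydroxy-5-methoxyphenyl 4-{[5,7-bis(benzyloxy)-2-(4-methoxyphenyl)-4-oxo-4H-chromen-8-yl]oxy}benzoate | COc1ccc(-c2cc(=O)c3c(OCc4ccccc4)cc(OCc4ccccc4)c(Oc4ccc(C(=O)Oc5cc(OC)cc(O)c5C(C)=O)cc4)c3o2)cc1 | intermediate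
18 | 1-(4-{[5,7-bis(benzyloxy)-2-(4-methoxyphenyl)-4-oxo-4H-chromen-8-yl]oxy}phenyl)-3-(2,6-dihydroxy-4-methoxyphenyl)propane-1,3-dione | COc1ccc(-c2cc(=O)c3c(OCc4ccccc4)cc(OCc4ccccc4)c(Oc4ccc(C(=O)CC(=O)c5c(O)cc(OC)cc5O)cc4)c3o2)cc1 | intermediate
19 | 5,7-bis(benzyloxy)-8-[4-(5-hydroxy-7-methoxy-4-oxo-4H-chromen-2-yl)phenoxy]-2-(4-methoxyphenyl)-4H-chromen-4-one | COc1ccc(-c2cc(=O)c3c(OCc4ccccc4)cc(OCc4ccccc4)c(Oc4ccc(-c5cc(=O)c6c(O)cc(OC)cc6o5)cc4)c3o2)cc1 | intermediate
20 | 5,7-dihydroxy-8-[4-(5-hydroxy-7-methoxy-4-oxo-4H-chromen-2-yl)phenoxy]-2-(4-methoxyphenyl)-4H-chromen-4-one (CNP0124888.0) | COc1ccc(-c2cc(=O)c3c(O)cc(O)c(Oc4ccc(-c5cc(=O)c6c(O)cc(OC)cc6o5)cc4)c3o2)cc1 | target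

## Step count and risk

Total step count: 14. Longest linear sequence: 13 steps (steps 1–5 and 7–14, from 1 to 20); step 6 is a one-step side branch.

**Step 9 (key step).** Three things may go wrong:
- intermolecular trifluoroacetylation of the ring at the carbon between the two benzyloxy groups could compete with ring closure;
- acid could cleave the enol ether if moisture enters, or remove the 5-O-benzyl group once the chelating carbonyl is in place;
- an E acid that isomerises slowly could in principle close onto the anisyl ring, although that carbon is meta to the methoxy group and a five-membered closure should be slower.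

Fallback, setting out from 8: ortho-formylation (MgCl2, Et3N, paraformaldehyde, MeCN, reflux), which can only go to the one free ortho carbon, should give methyl 4-[4,6-bis(benzyloxy)-3-formyl-2-hydroxyphenoxy]benzoate F1. Addition of lithium (4-methoxyphenyl)acetylide (from 4-ethynylanisole and n-BuLi, THF, −78 °C) should give the racemic propargylic alcohol methyl 4-{4,6-bis(benzyloxy)-2-hydroxy-3-[1-hydroxy-3-(4-methoxyphenyl)prop-2-yn-1-yl]phenoxy}benzoate F2. Oxidation with MnO2 in CH2Cl2 should give the ynone methyl 4-{4,6-bis(benzyloxy)-2-hydroxy-3-[3-(4-methoxyphenyl)prop-2-ynoyl]phenoxy}benzoate F3. Et2NH in EtOH then closes the pyranone by conjugate addition of the phenol and returns to the route at 14.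

**Step 1.** Benzylation may overrun to the tribenzyl ether or stop early, and C-benzylation of the phloroglucinol-type ring is possible. Fallback, setting out from 1: exhaustive benzylation (excess BnBr, K2CO3, DMF, 60 °C) to 2,4,6-tris(benzyloxy)benzaldehyde F4, then chelation-directed removal of one ortho benzyl group with MgBr2·OEt2 in toluene/ether at reflux, which returns to the route at 2.

**Step 4.** The substitution may be slow, because the phenoxide has two ortho substituents and a para ester activates only moderately. Air oxidation of the electron-rich phenoxide and cleavage of the methyl ester at high temperature are the competing processes. Fallback, setting out from 5: copper-catalysed Ullmann-type coupling with methyl 4-iodobenzoate (CuI, picolinic acid, K3PO4, DMSO, 85 °C), a ligand system suited to hindered phenols, which returns to the route at 7.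

**Step 7.** The donor-substituted arylalkyne is a weak acceptor and the phenoxide is hindered, so addition may be slow. Prolonged heating with base could also allow migration of the ester-bearing aryl group between the two adjacent oxygens (Smiles-type), although the phenoxide of 8, meta to both benzyloxy groups, should be the favoured one. Fallback, setting out from 8: addition to the more electrophilic 3-(4-methoxyphenyl)propiolaldehyde (Et3N cat., MeCN, rt) should give (Z)-3-{3,5-bis(benzyloxy)-2-[4-(methoxycarbonyl)phenoxy]phenoxy}-3-(4-methoxyphenyl)acrylaldehyde F5. Pinnick oxidation (NaClO2, NaH2PO4, 2-methyl-2-butene, t-BuOH/H2O) then returns to the route at 12 and also bypasses step 8.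

**Step 12.** The polyanion may aggregate and react sluggishly, or the aryl ester may be cleaved intermolecularly instead of undergoing acyl transfer. Fallback, setting out from 15: conversion with oxalyl chloride and catalytic DMF into 4-{[5,7-bis(benzyloxy)-2-(4-methoxyphenyl)-4-oxo-4H-chromen-8-yl]oxy}benzoyl chloride F6, which is added to the trilithium salt of 16 (LiN(SiMe3)2, 4 equiv, THF, −78 °C). Direct C-acylation of the enolate returns to the route at 18 without passing through 17.

**Step 14.** The C2=C3 bond of either pyranone could be over-reduced on prolonged exposure, or the reaction could stall because the biflavone is poorly soluble. Fallback, setting out from 19: Lewis-acid debenzylation with BCl3 and pentamethylbenzene as cation trap in CH2Cl2 at −78 °C, which leaves the non-chelated methyl ethers in place and returns to the route at 20.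

## Further compounds

F1 | step 9 | methyl 4-[4,6-bis(benzyloxy)-3-formyl-2-hydroxyphenoxy]benzoate | COC(=O)c1ccc(Oc2c(O)c(C=O)c(OCc3ccccc3)cc2OCc2ccccc2)cc1
F2 | step 9 | methyl 4-{4,6-bis(benzyloxy)-2-hydroxy-3-[1-hydroxy-3-(4-methoxyphenyl)prop-2-yn-1-yl]phenoxy}benzoate (racemic) | COC(=O)c1ccc(Oc2c(O)c(C(O)C#Cc3ccc(OC)cc3)c(OCc3ccccc3)cc2OCc2ccccc2)cc1
F3 | step 9 | methyl 4-{4,6-bis(benzyloxy)-2-hydroxy-3-[3-(4-methoxyphenyl)prop-2-ynoyl]phenoxy}benzoate | COC(=O)c1ccc(Oc2c(O)c(C(=O)C#Cc3ccc(OC)cc3)c(OCc3ccccc3)cc2OCc2ccccc2)cc1
F4 | step 1 | 2,4,6-tris(benzyloxy)benzaldehyde | O=Cc1c(OCc2ccccc2)cc(OCc2ccccc2)cc1OCc1ccccc1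
F0 | step 4 | none | none
F5 | step 7 | (Z)-3-{3,5-bis(benzyloxy)-2-[4-(methoxycarbonyl)phenoxy]phenoxy}-3-(4-methoxyphenyl)acrylaldehyde | O=C/C=C(\Oc1cc(OCc2ccccc2)cc(OCc2ccccc2)c1Oc1ccc(C(=O)OC)cc1)c1ccc(OC)cc1
F6 | step 12 | 4-{[5,7-bis(benzyloxy)-2-(4-methoxyphenyl)-4-oxo-4H-chromen-8-yl]oxy}benzoyl chloride | COc1ccc(-c2cc(=O)c3c(OCc4ccccc4)cc(OCc4ccccc4)c(Oc4ccc(C(Cl)=O)cc4)c3o2)cc1
F0 | step 14 | none | none
A1 | alternative 1 | methyl 4-[2,4-bis(benzyloxy)-6-(methoxymethoxy)phenoxy]benzoate | COC(=O)c1ccc(Oc2c(OCOC)cc(OCc3ccccc3)cc2OCc2ccccc2)cc1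
A2 | alternative 1 | 1,5-bis(benzyloxy)-2-(ethynyloxy)-3-(methoxymethoxy)benzene | C#COc1c(OCOC)cc(OCc2ccccc2)cc1OCc1ccccc1
A3 | alternative 1 | methyl coumalate (methyl 2-oxo-2H-pyran-5-carboxylate) | COC(=O)c1ccc(=O)oc1
A4 | alternative 2 | 5,7-bis(benzyloxy)-8-[4-(5,7-dimethoxy-4-oxo-4H-chromen-2-yl)phenoxy]-2-(4-methoxyphenyl)-4H-chromen-4-one | COc1ccc(-c2cc(=O)c3c(OCc4ccccc4)cc(OCc4ccccc4)c(Oc4ccc(-c5cc(=O)c6c(OC)cc(OC)cc6o5)cc4)c3o2)cc1
A5 | alternative 2 | 3,5-dimethoxy-2-(trimethylsilyl)phenyl trifluoromethanesulfonate | COc1cc(OC)cc(OS(=O)(=O)C(F)(F)F)c1[Si](C)(C)C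
A6 | alternative 2 | 3-(4-{[5,7-bis(benzyloxy)-2-(4-methoxyphenyl)-4-oxo-4H-chromen-8-yl]oxy}phenyl)propiolic acid | COc1ccc(-c2cc(=O)c3c(OCc4ccccc4)cc(OCc4ccccc4)c(Oc4ccc(C#CC(=O)O)cc4)c3o2)cc1
A7 | alternative 3 | 5,7-bis(benzyloxy)-8-[4-(1,3-dioxolan-2-yl)phenoxy]-2-(4-methoxyphenyl)-4H-chromen-4-one | COc1ccc(-c2cc(=O)c3c(OCc4ccccc4)cc(OCc4ccccc4)c(Oc4ccc(C5OCCO5)cc4)c3o2)cc1
A8 | alternative 3 | 1-{4,6-bis(benzyloxy)-3-[4-(1,3-dioxolan-2-yl)phenoxy]-2-{[1-(4-methoxyphenyl)ethenyl]oxy}phenyl}prop-2-en-1-one | C=CC(=O)c1c(OCc2ccccc2)cc(OCc2ccccc2)c(Oc2ccc(C3OCCO3)cc2)c1OC(=C)c1ccc(OC)cc1
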